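The earlier runs and the new flask were generated by integration for substances that don't exist; the scatter is artificial.

Target cannot be made from side product: the steps thought possible lead into it and not out of it. What side product takes from the charge is therefore lost to target, and that loss is the number to carry to the flasks below.

| flask | substrate | temperature | remark | time |
|---|---|---|---|---|
| dawn | 2 mM | 35 °C | run made earlier |  |
| south-west | 1.0 mM | 65 °C |  | 3.0 min |
| north-east | 1.0 mM | 35 °C |  | 3.0 min |
| south | 1.0 mM | 50 °C |  | 3.0 min |

dawn run (percent of the substrate charged)

| time / s | intermediate C / % | side product / % | target / % | intermediate D / % | substrate / % |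
|---|---|---|---|---|---|
| 10.0 | 2.7 | 10.8 | 0.3 | 0 | 44.2 |
| 20.0 | 5.9 | 18.6 | 0.1 | 0.4 | 23.7 |
| 40.0 | 13.7 | 25.9 | 0.3 | 2.2 | 7.5 |

(readings scatter by 0.3 percentage points)

- which of these there is most of at the end, counted by the substrate in it, south-west (side product / target / intermediate C / intermediate D)
- which of these there is most of at the end, counted by the substrate in it, north-east (side product / target / intermediate C / intermediate D)
- which of these there is most of at the end, counted by the substrate in it, south (side product / target / intermediate C / intermediate D)
- the largest of these amounts at the end, in percent of the substrate charged, south-west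
- the largest of these amounts at the end, in percent of the substrate charged, north-east
- the largest of these amounts at the end, in percent of the substrate charged, south

In the dawn flask at 40.0 s, substrate stands at 7.5 % and target at 0.3 %, while 50.4 % of the charge sits in forms not read. Let side product V take a fixed share f, its selectivity, of the substrate A lost: dV/dt = −f dA/dt. This integrates in closed form, since V + fA stays constant, and V reaches V∞ once substrate has gone:

f = (25.9 % − 10.8 %) / (44.2 % − 7.5 %) = 0.411

V∞ = 25.9 % + f · 7.5 % = 29.0 %

R = 100 % − V∞ = 71.0 %

R is the target ceiling, the part of the charge that side product leaves. Self-condensation product draws on it too, and the effect of temperature on f is a guess.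

In the dawn flask at 35 °C, the last reading of target, at 40.0 s, lies far below R.

The forecast gives side product for north-east at 30 %, close to V∞. For south it gives target at 47 % and for south-west target at 55 %, saying “the chain largely finishes and target leads”; both lie under R.

North-east ends with side product largest at 32.2 %, south with target at 62.1 %, and south-west with target at 67.1 %.

    substrate → intermediate A (k = 0.0360 s⁻¹, Ea = 88.0 kJ mol⁻¹)
    intermediate B → side product (k = 0.0600 s⁻¹, Ea = 72.0 kJ mol⁻¹)
    intermediate A → intermediate C (k = 0.0130 s⁻¹, Ea = 74.0 kJ mol⁻¹)
    intermediate C → intermediate D (k = 0.00850 s⁻¹, Ea = 77.0 kJ mol⁻¹)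
    intermediate D → target (k = 0.0110 s⁻¹, Ea = 79.0 kJ mol⁻¹)
    substrate → side product (k = 0.0120 s⁻¹, Ea = 84.0 kJ mol⁻¹)
    substrate + target ⇌ idle adduct, settled at all times (K = 30000 L mol⁻¹, ΔH = 23.0 kJ mol⁻¹)
    2 substrate → self-condensation product (k = 6.70 L mol⁻¹ s⁻¹, Ea = 43.0 kJ mol⁻¹)
    intermediate B → intermediate C (k = 0.0130 s⁻¹, Ea = 87.0 kJ mol⁻¹)
    substrate ⇌ intermediate B (K = 0.360, k = 0.0190 s⁻¹, Ea = 90.0 kJ mol⁻¹, ΔH = 3.00 kJ mol⁻¹)
    (constants at 35 °C)

South-west target stops 3.9 percentage points under R, with 30.6 % of side product and 2.27 % of self-condensation product beside it. In the neighbour of south charged with 1.7 mM of substrate, side product stands at 30.9 % and self-condensation product at 7.47 %, and target ends 11 points under R, at 60.1 %.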